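I start from how slowly the starting material goes. After 6.00 min the south-east run still holds 10.8% of it and the south-west run 8.3%, though their catalyst differs by a factor of 1.52. So I work with the fraction left: what is spent is one minus that fraction, and I ask how much of it became target.

| setting | south-east | south-west | flask |
|---|---|---|---|
| starting material | 2 M | 2 M | 2.0 M |
| protic impurity | 0.10 M | 0.10 M | 0.100 M |
| catalyst | 25 mM | 38 mM | 50 mM |
| remark | run made earlier | run made earlier |  |
| time |  |  | 10 min |

| run | time / min | isomer of the product / % | target / % | starting material / % |
|---|---|---|---|---|
| south-east | 0.500 | 0.9 | 4.5 | 72.0 |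
| south-east | 0.833 | 2.9 | 7.1 | 59.5 |
| south-east | 1.50 | 7.1 | 10.4 | 42.0 |
| south-east | 3.00 | 16.6 | 14.7 | 23.3 |
| south-east | 6.00 | 31.2 | 18.9 | 10.8 |
| south-west | 0.500 | 1.8 | 7.0 | 69.7 |
| south-west | 0.833 | 3.8 | 10.5 | 56.3 |
| south-west | 1.50 | 10.0 | 15.0 | 38.9 |
| south-west | 3.00 | 21.0 | 20.4 | 19.7 |
| south-west | 6.00 | 37.2 | 25.4 | 8.3 |

(each reading ± 0.3 percentage points)

- ratio of isomer of the product to target at 8.0 s
- ratio of isomer of the product to target at 10 min
- which of isomer of the product and target there is more of at 10 min

- the numbers in the tables scatter by 0.3 percentage points (one standard deviation)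
- a reading or a percentage of target counts all its forms, free or not

Suppose the way to target goes with [catalyst] and the other way does not. Then target over the rest of the spent material, a selectivity factor, equals [catalyst] over a constant. At 6.00 min the south-east run gives that constant as 93.0 mM and the south-west run as 99.2 mM. I keep the mean, 96.1 mM, and call it the break-even catalyst: the [catalyst] at which spent starting material splits evenly between target and the rest.

But the south-east run at 3.00 min gives 105 mM, more than at 6.00 min, so the constant drifts. I accept that drift as the error of the estimate. For the flask, target then takes 34.2% of what is spent, and the ratio would be 1.92 if the rest were isomer.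

But in the runs the rest is not all isomer. The south-west balance at 6.00 min misses 29.1%, and at 3.00 min it missed 38.9%. In that run isomer grew meanwhile at 0.159 min⁻¹ of the missing part. If that growth goes with [catalyst], it scales to 0.209 min⁻¹ for the flask. If the flask misses as much at 6.00 min, my estimate of its missing part at 10 min is 12.6%. Taking the whole charge as spent, I commit to a ratio of 1.55.

The forecast says 0.06 at 8.0 s, 1.7 at 10 min, with isomer of the product ahead, starting from “Mass balance is far from closed”. My late ratio is lower, with the same leader. For the early ratio I have no reckoning of my own.

The flask gives 0.0722 at 8.0 s and 1.57 at 10 min, with isomer of the product ahead, 50.1% against 31.9% of target.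

    starting material ⇌ other conformer (K = 2.50, k = 0.00850 s⁻¹)
    starting material + catalyst → catalyst + target (k = 0.0780 M⁻¹ s⁻¹)
    catalyst + other conformer → catalyst + isomer of the product (k = 0.170 M⁻¹ s⁻¹)
    other conformer ⇌ dormant form (K = 0.560, k = 0.00340 s⁻¹)
    catalyst + target ⇌ idle complex (K = 1.00 M⁻¹, k = 0.150 M⁻¹ s⁻¹)
    starting material + protic impurity → quenched substrate (k = 0.0170 M⁻¹ s⁻¹)

At 10.0 min the flask still holds 5.59% of other conformer and 5.11% of dormant form. At 100 min these stand at 0% and 0%, and the ratio is 1.80, against the 1.92 from the break-even catalyst.

The neighbour flask with 0.20 M of catalyst stands above the break-even catalyst, so the rule puts target ahead, with a share of the spent material of 67.5% and a ratio of 0.480. Computed, at 10 min and with 0.0710% of the starting material left, this neighbour holds 57.0% target and 38.0% isomer of the product, a ratio of 0.667: target leads, with a smaller share than the rule gave.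

The earlier runs and the new flask stem from a simulated flask for substances that don't exist.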